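The target contains a C4–C3–C3''–C4'' 1,4-diketone whose ends carry identical 5,7-dioxygenated rings A and A''. This hidden symmetry is traced back to diketone 5, the oxidative dimer of one fluoroacetophenone, with a fluorine ortho to each carbonyl. In a single operation the mono-enolate of 5 is C-aroylated and the new enolate oxygen displaces the adjacent aryl fluoride: C2''–C3'' and O1''–C8a'' form, ring C'' closes, and the two halves become different. The untouched ketone, its C3 methylene and its ortho fluorine then build ring C through a reagent-controlled aldol, a second fluoride displacement with C3 equilibration, and hydrogenolysis.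

Key step: step 4

Remark on locants: unprimed locants (O1, C2, C3, C4, C8a, rings A, B, C) belong to the flavanone half, double-primed ones to the flavone half.

Assumption: (−)-Ipc2BOTf (from (+)-α-pinene) is taken to direct its Z-enolate to the Si face of aldehyde 10, by analogy with chair transition states of related isopinocampheylboron reagents; if a trial shows the opposite sense, (+)-Ipc2BOTf is used with no other change.

Step 1
Reactants: 1 5-fluororesorcinol (5-fluorobenzene-1,3-diol)
Product: 2 1-(2-fluoro-4,6-dihydroxyphenyl)ethan-1-one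
Conditions: AcOH, BF3·OEt2, 90 °C
Reagents that add atoms: acetic acid, CC(=O)O
Why: Friedel–Crafts C-acetylation of the free resorcinol (possibly through the O-acetate and a Fries shift) should go to C4, para to one hydroxyl and ortho to the other, and not to the flanked C2, which puts fluorine ortho to the new ketone; it is run before benzylation so that no benzyl ether meets the Lewis acid.

Step 2
Reactants: 2 1-(2-fluoro-4,6-dihydroxyphenyl)ethan-1-one
Product: 3 1-[2,4-bis(benzyloxy)-6-fluorophenyl]ethan-1-one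
Conditions: BnBr (2.5 equiv), K2CO3, DMF, 70 °C
Reagents that add atoms: benzyl bromide, BrCc1ccccc1
Why: Williamson etherification of both phenols; warming is needed for the hydroxyl hydrogen-bonded to the ketone, and the fluoride on the electron-rich phenoxide ring should not be displaced.

Step 3
Reactants: 3 1-[2,4-bis(benzyloxy)-6-fluorophenyl]ethan-1-one (two molecules per molecule of product)
Product: 5 1,4-bis[2,4-bis(benzyloxy)-6-fluorophenyl]butane-1,4-dione, via lithium enolate 4 (not isolated)
Conditions: LiN(SiMe3)2 (1.05 equiv per ketone), THF, −78 °C; CuCl2 (1.1 equiv per ketone), DMF, −78 °C to rt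
Reagents that add atoms: second molecule of ketone 3, CC(=O)c1c(F)cc(OCc2ccccc2)cc1OCc1ccccc1
Why: Oxidative homocoupling of a ketone enolate, in which two molecules of 3 are joined at their methyl carbons: divalent copper (CuCl2) oxidises enolate 4 by one electron and two α-keto radicals (or copper enolates) combine at carbon; LiN(SiMe3)2 enolises the methyl ketone without metalating the arene C–H between F and OBn or the benzylic CH2 groups.

Step 4
Reactants: 5 1,4-bis[2,4-bis(benzyloxy)-6-fluorophenyl]butane-1,4-dione, 6 4-(benzyloxy)benzoyl chloride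
Product: 9 3-{2-[2,4-bis(benzyloxy)-6-fluorophenyl]-2-oxoethyl}-5,7-bis(benzyloxy)-2-[4-(benzyloxy)phenyl]-4H-chromen-4-one, via mono-lithium enolate 7 (not isolated), via triketone 8 (not isolated)
Conditions: LiN(SiMe3)2 (2.1 equiv), THF, −78 °C; 6 (1.0 equiv), −78 to 0 °C; aq NH4Cl; crude 8, K2CO3, DMF, 80 °C
Reagents that add atoms: none
Why: One equivalent of LiN(SiMe3)2 converts 5 into mono-enolate 7, which attacks the aroyl chloride at carbon in a Claisen-type C-acylation, and the second equivalent of base holds the more acidic product as its β-diketonate, which is triketone 8 after the quench. With K2CO3 in DMF the diketonate oxygen on C2'' adds to the fluorine-bearing C8a'', ortho to the C4'' carbonyl, and fluoride leaves from the Meisenheimer adduct; both benzyloxy groups are meta to fluorine and so do not oppose the attack. The closest known reaction type is the tandem enolate C-aroylation and intramolecular SNAr O-arylation of 2-fluoroaryl ketones that gives 3-substituted flavones. Ring C'' closes by a six-membered addition–elimination (6-exo attack on the arene carbon) that forms O1''–C8a'' after C2''–C3'', and no stereocentre is created. The step needs a single acylation and closure onto the nearer ring: the diketonate charge disfavours enolisation of the neighbouring CH2, the acid chloride is limiting, and attack on the distant fluoroarene would require a seven-membered ring. The C3 methylene, its ketone and the ring A fluorine pass through unchanged for the later closure of ring C.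

Step 5
Reactants: 9 3-{2-[2,4-bis(benzyloxy)-6-fluorophenyl]-2-oxoethyl}-5,7-bis(benzyloxy)-2-[4-(benzyloxy)phenyl]-4H-chromen-4-one, 10 4-(benzyloxy)benzaldehyde
Product: 13 (2S,3S)-1-[2,4-bis(benzyloxy)-6-fluorophenyl]-2-{5,7-bis(benzyloxy)-2-[4-(benzyloxy)phenyl]-4-oxo-4H-chromen-3-yl}-3-[4-(benzyloxy)phenyl]-3-hydroxypropan-1-one (syn aldol), via boron enolate 11 (not isolated), via boron aldolate 12 (not isolated)
Conditions: (−)-Ipc2BOTf (1.8 equiv), i-Pr2NEt, CH2Cl2, −78 °C; 10, −78 to −20 °C; H2O2, pH 7 buffer, MeOH, 0 °C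
Reagents that add atoms: none
Why: Reagent-controlled boron aldol: soft enolisation of the aryl ketone gives Z-enolate 11, which adds to 10 through a closed chair (Zimmerman–Traxler) transition state to the syn aldolate 12; the isopinocampheyl ligands direct attack to the Si face of the aldehyde, which sets the carbinol centre (S) (the future C2), the α-centre (S) follows from the syn relationship, and buffered peroxide frees the aldol without base.

Step 6
Reactants: 13 (2S,3S)-syn aldol from step 5
Product: 15 (2S,3R)-5,7-bis(benzyloxy)-2-[4-(benzyloxy)phenyl]-3-{5,7-bis(benzyloxy)-2-[4-(benzyloxy)phenyl]-4-oxo-4H-chromen-3-yl}-2,3-dihydro-4H-chromen-4-one (trans), via cis-flavanone 14 (not isolated)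
Conditions: KN(SiMe3)2 (1.05 equiv), THF, −78 to 0 °C; DBU (0.2 equiv), 25 °C
Reagents that add atoms: none
Why: Intramolecular SNAr O-arylation: the potassium alkoxide, formed by fast O–H deprotonation in the cold, attacks C8a of ring A (fluorine ortho to the C4 carbonyl, both benzyloxy groups meta to it) through a six-membered transition state, so that only O1–C8a forms and the carbinol centre becomes C2 (S) unchanged; DBU then epimerises the first-formed cis (2S,3S)-flavanone 14 at the doubly activated C3–H, through the enolate, to the thermodynamically preferred diequatorial trans (2S,3R) isomer.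

Step 7
Reactants: 15 (2S,3R)-trans-flavanone hexabenzyl ether from step 6
Product: 16 (2S,3R)-3-[5,7-dihydroxy-2-(4-hydroxyphenyl)-4-oxo-4H-chromen-3-yl]-5,7-dihydroxy-2-(4-hydroxyphenyl)-2,3-dihydro-4H-chromen-4-one (target)
Conditions: H2 (1 atm), 10% Pd/C, THF–MeOH, rt
Reagents that add atoms: none
Why: Hydrogenolysis of the six benzyl aryl ethers over Pd/C at 1 atm is neutral, so the flavone enone, both ketones and the base-sensitive C2 and C3 centres should stay untouched.

Compound list
1 | 5-fluororesorcinol | Oc1cc(O)cc(F)c1 | starting material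
2 | 1-(2-fluoro-4,6-dihydroxyphenyl)ethan-1-one | CC(=O)c1c(O)cc(O)cc1F | intermediate
3 | 1-[2,4-bis(benzyloxy)-6-fluorophenyl]ethan-1-one | CC(=O)c1c(F)cc(OCc2ccccc2)cc1OCc1ccccc1 | intermediate
4 | lithium enolate of 3 | [Li]OC(=C)c1c(F)cc(OCc2ccccc2)cc1OCc1ccccc1 | intermediate
5 | 1,4-bis[2,4-bis(benzyloxy)-6-fluorophenyl]butane-1,4-dione | O=C(CCC(=O)c1c(F)cc(OCc2ccccc2)cc1OCc1ccccc1)c1c(F)cc(OCc2ccccc2)cc1OCc1ccccc1 | intermediate
6 | 4-(benzyloxy)benzoyl chloride | O=C(Cl)c1ccc(OCc2ccccc2)cc1 | starting material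
7 | mono-lithium (Z)-enolate of 5 | [Li]O/C(=C\CC(=O)c1c(F)cc(OCc2ccccc2)cc1OCc1ccccc1)c1c(F)cc(OCc2ccccc2)cc1OCc1ccccc1 | intermediate
8 | 2-[4-(benzyloxy)benzoyl]-1,4-bis[2,4-bis(benzyloxy)-6-fluorophenyl]butane-1,4-dione (triketone, racemic and enolisable at C2) | O=C(CC(C(=O)c1ccc(OCc2ccccc2)cc1)C(=O)c1c(F)cc(OCc2ccccc2)cc1OCc1ccccc1)c1c(F)cc(OCc2ccccc2)cc1OCc1ccccc1 | intermediate
9 | 3-{2-[2,4-bis(benzyloxy)-6-fluorophenyl]-2-oxoethyl}-5,7-bis(benzyloxy)-2-[4-(benzyloxy)phenyl]-4H-chromen-4-one | O=C(Cc1c(-c2ccc(OCc3ccccc3)cc2)oc2cc(OCc3ccccc3)cc(OCc3ccccc3)c2c1=O)c1c(F)cc(OCc2ccccc2)cc1OCc1ccccc1 | intermediate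
10 | 4-(benzyloxy)benzaldehyde | O=Cc1ccc(OCc2ccccc2)cc1 | starting material
11 | diisopinocampheylboron (Z)-enolate of 9 (isopinocampheyl groups from (+)-α-pinene) | B([C@@H]1C[C@@H]2C[C@H]([C@H]1C)C2(C)C)([C@@H]1C[C@@H]2C[C@H]([C@H]1C)C2(C)C)O/C(=C\c1c(-c2ccc(OCc3ccccc3)cc2)oc2cc(OCc3ccccc3)cc(OCc3ccccc3)c2c1=O)c1c(F)cc(OCc2ccccc2)cc1OCc1ccccc1 | intermediate
12 | O-diisopinocampheylboryl derivative of 13 (syn boron aldolate) | O=C(c1c(F)cc(OCc2ccccc2)cc1OCc1ccccc1)[C@@H](c1c(-c2ccc(OCc3ccccc3)cc2)oc2cc(OCc3ccccc3)cc(OCc3ccccc3)c2c1=O)[C@H](OB([C@@H]1C[C@@H]2C[C@H]([C@H]1C)C2(C)C)[C@@H]1C[C@@H]2C[C@H]([C@H]1C)C2(C)C)c1ccc(OCc2ccccc2)cc1 | intermediate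
13 | (2S,3S)-1-[2,4-bis(benzyloxy)-6-fluorophenyl]-2-{5,7-bis(benzyloxy)-2-[4-(benzyloxy)phenyl]-4-oxo-4H-chromen-3-yl}-3-[4-(benzyloxy)phenyl]-3-hydroxypropan-1-one | O=C(c1c(F)cc(OCc2ccccc2)cc1OCc1ccccc1)[C@@H](c1c(-c2ccc(OCc3ccccc3)cc2)oc2cc(OCc3ccccc3)cc(OCc3ccccc3)c2c1=O)[C@H](O)c1ccc(OCc2ccccc2)cc1 | intermediate
14 | (2S,3S)-5,7-bis(benzyloxy)-2-[4-(benzyloxy)phenyl]-3-{5,7-bis(benzyloxy)-2-[4-(benzyloxy)phenyl]-4-oxo-4H-chromen-3-yl}-2,3-dihydro-4H-chromen-4-one (cis) | O=C1c2c(OCc3ccccc3)cc(OCc3ccccc3)cc2O[C@H](c2ccc(OCc3ccccc3)cc2)[C@@H]1c1c(-c2ccc(OCc3ccccc3)cc2)oc2cc(OCc3ccccc3)cc(OCc3ccccc3)c2c1=O | intermediate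
15 | (2S,3R)-5,7-bis(benzyloxy)-2-[4-(benzyloxy)phenyl]-3-{5,7-bis(benzyloxy)-2-[4-(benzyloxy)phenyl]-4-oxo-4H-chromen-3-yl}-2,3-dihydro-4H-chromen-4-one (trans) | O=C1c2c(OCc3ccccc3)cc(OCc3ccccc3)cc2O[C@H](c2ccc(OCc3ccccc3)cc2)[C@H]1c1c(-c2ccc(OCc3ccccc3)cc2)oc2cc(OCc3ccccc3)cc(OCc3ccccc3)c2c1=O | intermediate
16 | (2S,3R)-3-[5,7-dihydroxy-2-(4-hydroxyphenyl)-4-oxo-4H-chromen-3-yl]-5,7-dihydroxy-2-(4-hydroxyphenyl)-2,3-dihydro-4H-chromen-4-one | O=C1c2c(O)cc(O)cc2O[C@H](c2ccc(O)cc2)[C@H]1c1c(-c2ccc(O)cc2)oc2cc(O)cc(O)c2c1=O | target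

Total step count: 7. Longest linear sequence: 7 steps (1 to 16).

Steps most likely to fail

Step 6 carries the largest risk. The alkoxide of 13 can fragment by retro-aldol, because the departing enolate is stabilised, and recombine without facial control; the acidic α-C–H can also be removed and water lost before the ring closes. The first process erodes the C2 configuration and the second diverts material, and ring opening by retro-oxa-Michael during the C3 equilibration would erode C2 as well. The fallback gives up the enantioselective aldol and sets out from 9 and 10. K2CO3 in DMF at 60 °C should run aldol addition, fluoride displacement and C3 equilibration in one pot, with the reversible aldol and dehydration equilibria drained by the irreversible ring closure. This should give the racemic trans-flavanone, that is 15 together with its (2R,3S)-enantiomer F1. Preparative chromatography on a chiral stationary phase (cellulose tris(3,5-dimethylphenylcarbamate)) then delivers 15, where the route is rejoined.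

Step 5 is the second risk. Enolisation of the hindered, twisted aryl ketone by the bulky boron triflate may be slow or incomplete, the flavone carbonyl may bind the reagent, and facial discrimination may be poor. The fallback sets out from 9 and replaces C–C bond formation under reagent control by an asymmetric reduction. C-aroylation of 9 with a second portion of 6 (LiN(SiMe3)2, THF, −78 °C, cold quench) should give the 1,3-diketone F2. Asymmetric transfer hydrogenation with dynamic kinetic resolution (RuCl[(S,S)-TsDPEN](p-cymene), HCO2H–Et3N, rt) should then reduce only the unhindered 4-benzyloxyphenyl ketone, the other being flanked by two ortho substituents. The usual aryl ketone model predicts the (S)-carbinol, and the α-centre is labile under the conditions. The product is 13 and, if formed, its C2 epimer, the (2R,3S)-anti aldol F3. Both are taken through step 6, where C3 is equilibrated in any case, so the route is rejoined at 13.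

Step 4 is the third risk. Aroylation may occur at both methylenes or on the enolate oxygen, or conversion may stop short and leave a mixture that is hard to separate. The fallback sets out from 3 and assembles the triketone from two different halves. Aroylation of 3 with 6 (LiN(SiMe3)2, THF, −78 °C) should give 1-[2,4-bis(benzyloxy)-6-fluorophenyl]-3-[4-(benzyloxy)phenyl]propane-1,3-dione F4. A second portion of 3 is brominated with PhNMe3Br3 in THF to 2-bromo-1-[2,4-bis(benzyloxy)-6-fluorophenyl]ethan-1-one F5. C-alkylation of F4 with F5 (K2CO3, acetone, rt) should give triketone 8, where the route is rejoined; 8 is cyclised with K2CO3 in DMF as in step 4 to 9.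

Further compounds
F1 | step 6 | (2R,3S)-5,7-bis(benzyloxy)-2-[4-(benzyloxy)phenyl]-3-{5,7-bis(benzyloxy)-2-[4-(benzyloxy)phenyl]-4-oxo-4H-chromen-3-yl}-2,3-dihydro-4H-chromen-4-one (enantiomer of 15) | O=C1c2c(OCc3ccccc3)cc(OCc3ccccc3)cc2O[C@@H](c2ccc(OCc3ccccc3)cc2)[C@@H]1c1c(-c2ccc(OCc3ccccc3)cc2)oc2cc(OCc3ccccc3)cc(OCc3ccccc3)c2c1=O
F2 | step 5 | 1-[2,4-bis(benzyloxy)-6-fluorophenyl]-2-{5,7-bis(benzyloxy)-2-[4-(benzyloxy)phenyl]-4-oxo-4H-chromen-3-yl}-3-[4-(benzyloxy)phenyl]propane-1,3-dione | O=C(c1c(F)cc(OCc2ccccc2)cc1OCc1ccccc1)C(c1c(-c2ccc(OCc3ccccc3)cc2)oc2cc(OCc3ccccc3)cc(OCc3ccccc3)c2c1=O)C(=O)c1ccc(OCc2ccccc2)cc1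
F3 | step 5 | (2R,3S)-1-[2,4-bis(benzyloxy)-6-fluorophenyl]-2-{5,7-bis(benzyloxy)-2-[4-(benzyloxy)phenyl]-4-oxo-4H-chromen-3-yl}-3-[4-(benzyloxy)phenyl]-3-hydroxypropan-1-one (anti aldol, C2 epimer of 13) | O=C(c1c(F)cc(OCc2ccccc2)cc1OCc1ccccc1)[C@H](c1c(-c2ccc(OCc3ccccc3)cc2)oc2cc(OCc3ccccc3)cc(OCc3ccccc3)c2c1=O)[C@H](O)c1ccc(OCc2ccccc2)cc1
F4 | step 4 | 1-[2,4-bis(benzyloxy)-6-fluorophenyl]-3-[4-(benzyloxy)phenyl]propane-1,3-dione | O=C(CC(=O)c1ccc(OCc2ccccc2)cc1)c1c(F)cc(OCc2ccccc2)cc1OCc1ccccc1
F5 | step 4 | 2-bromo-1-[2,4-bis(benzyloxy)-6-fluorophenyl]ethan-1-one | O=C(CBr)c1c(F)cc(OCc2ccccc2)cc1OCc1ccccc1
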